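**Remark on the chemistry:** the target is drawn as the free hydrogen sulfate. The sulfate monoester is carried as its sodium salt and protonated only in the last operation. The tetralin locants of the target are used for all intermediates, also in names: C1 bears the pendant aryl ring, C2 carries C9', C3 carries C9, C4 is the benzylic CH2, ring A is C4a–C8a.

## Analysis of the target

The target is a 1-aryltetralin cyclolignan. Ring A is a pentasubstituted benzene (6-OMe, 7-OH, 8-OMe), ring B is the carbocycle C1–C4, and a 4-hydroxy-3,5-dimethoxyphenyl ring hangs from C1. Three contiguous stereocentres, C1 (R), C2 (S) and C3 (S), are all-trans: the C1 aryl is anti to C9' on C2, and C9' is anti to C9 on C3. C2 and C3 each carry one CH2O carbon, but only C9' is sulfated, so the two arms must be told apart without ambiguity. The two phenols would take up SO3 before any aliphatic alcohol, and the alkyl hydrogen sulfate is polar and acid-labile, so sulfation has to come late on a substrate with capped phenols. C1 is a diarylmethine flanked by the peri C8 methoxy group, which crowds every bond formed at C1. The same peri interaction means that the all-trans isomer cannot be assumed to be the thermodynamic sink of ring B. The strategy rests on one feature: at the carboxyl oxidation level ring B is a cyclic 2,3-disubstituted succinate, so the C2–C3 bond joins two ester α-carbons and can be made by oxidising a tethered bis-enolate. Unequal esters (methyl at C9', tert-butyl at C9) then solve the differentiation.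

## Retrosynthetic reasoning

**C9'–O–S and the protecting groups (23 ⇐ 22 ⇐ 21 ⇐ 20).** The sulfate is put on last among the bond-forming events. This requires that C9'–OH is the only free hydroxyl: both phenols are benzyl ethers and C9–OH is a silyl ether, which defines 20. After sulfation (21) the silyl ether is removed with buffered fluoride (22). The benzyl ethers go last by hydrogenolysis, which touches neither the sulfate nor the diarylmethine, to give 23.

**C9 and C9' back to the carboxyl level (20 ⇐ 19 ⇐ 18 ⇐ 17 ⇐ 16).** Both CH2O carbons are traced to esters of different kind in 16. In the forward direction acid cleaves only the tert-butyl ester (17), borane reduces only the free acid (18), the new alcohol is silylated (19), and hydride then reduces the methyl ester (20). The two arms are therefore different by construction and no selective reaction between two like alcohols is needed.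

**C2–C3, the key cut (16 ⇐ 15 ⇐ 14).** Cutting C2–C3 opens ring B, removes two stereocentres and leaves C1 in place. No other ring bond joins two carbons that can both be made nucleophilic by the same base. The precursor 14 is an acyclic diester whose two α-carbons sit on arms held ortho to each other on ring A. The forward reaction must double-deprotonate 14 to 15 and then oxidise by one electron. It must close the six-membered ring faster than chains couple with each other, place C9' anti to the C1 aryl, and place the two esters trans.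

**C1–C1' (14 ⇐ 8 + 13).** The 3,3-diarylpropanoate 14 is cut at the bond to the pendant ring. This gives the cinnamate 8 on ring A and the arylboronic acid 13, to be joined by a rhodium-catalysed asymmetric conjugate addition. The cut is made here and not at C1–C8a because the di-ortho-substituted ring A is better as the electrophile, while the unhindered, symmetric pendant ring makes a well-behaved aryl nucleophile. The catalyst fixes the absolute configuration.

**C1–C8a and the C4 arm (8 ⇐ 6 + 7; 6 ⇐ 5 ⇐ 3 + 4; 3 ⇐ 2 ⇐ 1).** The cinnamate is cut at the aryl–vinyl bond (Heck coupling of 6 with 7). The propanoate arm of 6 comes from the aldehyde 3 by olefination with 4 and a conjugate reduction that must spare the aryl bromide. The bromide is placed ortho to the formyl group of 2, the only type of free position on that ring, after the phenol of 1 has been benzylated. The formyl carbon thus becomes C4 and the brominated carbon becomes C8a.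

**The boronic acid (13 ⇐ 12 ⇐ 11 ⇐ 10 ⇐ 9).** The C–B bond is made by bromine–lithium exchange on 10 and borylation. Compound 10 is the benzyl ether of 9.

## Alternatives that were turned down

**Alternative 1:** oxidative dimerisation of a chiral sinapoyl imide.
- Disconnection: C2–C3 and C1–C8a are cut together, giving two molecules of the imide A1, (4S)-4-benzyl-3-[(E)-3-(4-hydroxy-3,5-dimethoxyphenyl)prop-2-enoyl]-1,3-oxazolidin-2-one.
- Forward key step: Ag2O (or FeCl3 under O2) oxidises A1 to phenoxyl radicals with spin at the β-carbon. β–β coupling gives a bis-quinone methide; one half tautomerises and its ring closes onto the other quinone methide, giving the dihydronaphthalene bis-imide A2.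
- For it: no other plan is shorter to the skeleton. All carbons, ring B and the trans C1/C2 pair arise in one step from a monomer about two steps from sinapic acid, with no protecting groups. On step count to the carbon framework it is clearly stronger than the chosen route.
- Against it for this target:
  - The two carbonyls of A2 are the same imide and differ only by conjugation to C3=C4, yet exactly one of them must end as a sulfate.
  - C3 is still sp2 and must be set by a reduction whose facial preference relative to C2 is not secured.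
  - Both phenols are free and would have to be capped before SO3·pyridine.
  - The absolute configuration depends on a remote auxiliary steering a radical–radical coupling that also has β–O coupling and oligomerisation open to it.
- Comparison: the chosen route spends more steps, but each of these open questions has a dedicated element in it: catalyst control at C1, A(1,3) control at C2, unequal esters for C9 versus C9', and benzyl ethers from the start.

**Alternative 2:** three-component arylalkylation of a ring B styrene.
- Disconnection: C1–C1' and C2–C9' are cut together. This gives the styrene A3 ((3S)-7-(benzyloxy)-3-[(benzyloxy)methyl]-6,8-dimethoxy-3,4-dihydronaphthalene, C1=C2 alkene), the aryl bromide 10 and the borylmethyl iodide A4 (2-(iodomethyl)-4,4,5,5-tetramethyl-1,3,2-dioxaborolane).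
- Forward key step: NiBr2·glyme, 4,4'-di-tert-butyl-2,2'-bipyridine and Zn turn A4 into a borylmethyl radical that adds to C2. The C1 benzylic radical is captured by the aryl–nickel species from 10, and reductive elimination gives A5.
- For it: it is convergent, and C9' arrives as a CH2–B group already distinct from the benzyl-protected C9. Oxidation, sulfation and one hydrogenolysis would then finish the synthesis, an endgame about half as long as the chosen one. On that point it is stronger.
- Against it for this target:
  - The alkene is internal and cyclic, a much poorer radical acceptor and nickel partner than a terminal styrene.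
  - The C1 radical sits beside the peri C8 methoxy group, so capture and reductive elimination are hindered.
  - β-Hydride loss from the C1–nickel species leads toward a naphthalene.
  - Direct coupling of 10 with A4 competes.
  - C3 must first be made enantiopure in A3, which costs steps, and the C1 configuration depends on substrate control two atoms away.
- Comparison: the chosen route forms its two critical bonds intramolecularly or under catalyst control instead of asking three components to meet at a hindered carbon.

**Alternative 3:** a one-carbon unit stitched in as C4.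
- Disconnection: C3–C4 and C4–C4a are cut, giving the diaryl aldehyde A6 ((3R,4R)-3-{[(tert-butyldimethylsilyl)oxy]methyl}-4-(3-hydroxy-2,4-dimethoxyphenyl)-4-(4-hydroxy-3,5-dimethoxyphenyl)butanal) and formaldehyde A7.
- Forward key step: a secondary amine catalyst condenses A7 at the aldehyde α-carbon C3 to an α-methylene iminium. The ring A carbon para to the phenol adds to its terminus, closing ring B to A8.
- For it: the phenols need no protection up to this point, C9 (aldehyde) and C9' (silyl ether) are distinct in A8, and an endgame of reduction, triple benzylation, desilylation, sulfation and hydrogenolysis would be shorter than the chosen one.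
- Against it for this target:
  - A6 already contains C1 and C2 with two different but very similar trioxygenated aryl groups on C1, so it is no easier to make than 14.
  - C3 is set by protonation α to an aldehyde, that is by the same uncertain ring B thermodynamics.
  - The free phenols must still be capped before sulfation.
  - The α-methylene aldehyde intermediate can polymerise or be attacked by the pendant ring.
- Comparison: the chosen route forms both new centres in one bond-forming event next to a fixed C1, and keeps the phenols masked throughout.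

Key step: step 9

## Route

**Step 1**
Reactants: 1 syringaldehyde
Product: 2 4-(benzyloxy)-3,5-dimethoxybenzaldehyde
Conditions: BnBr, K2CO3, DMF, 60 °C
Reagents that add atoms: benzyl bromide, BrCc1ccccc1
Why: Williamson etherification of the phenoxide; the benzyl ether masks the phenol against bromination, strong base and later sulfation and is removable by hydrogenolysis at the end.

**Step 2**
Reactants: 2 4-(benzyloxy)-3,5-dimethoxybenzaldehyde
Product: 3 4-(benzyloxy)-2-bromo-3,5-dimethoxybenzaldehyde
Conditions: NBS, MeCN, rt → 50 °C, dark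
Reagents that add atoms: N-bromosuccinimide, O=C1CCC(=O)N1Br
Why: Electrophilic aromatic bromination; the two equivalent free positions are ortho to one methoxy group and para to the other, so a single monobromide is expected and the unactivated benzyl ring is left alone.

**Step 3**
Reactants: 3 4-(benzyloxy)-2-bromo-3,5-dimethoxybenzaldehyde; 4 tert-butyl diethylphosphonoacetate
Product: 5 tert-butyl (E)-3-[4-(benzyloxy)-2-bromo-3,5-dimethoxyphenyl]prop-2-enoate
Conditions: NaH, THF, 0 °C → rt
Reagents that add atoms: none
Why: Horner–Wadsworth–Emmons olefination of an aryl aldehyde with a stabilised phosphonate gives the (E)-enoate and installs C3 and C9 with the tert-butyl ester in place.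

**Step 4**
Reactants: 5 tert-butyl (E)-3-[4-(benzyloxy)-2-bromo-3,5-dimethoxyphenyl]prop-2-enoate
Product: 6 tert-butyl 3-[4-(benzyloxy)-2-bromo-3,5-dimethoxyphenyl]propanoate
Conditions: Cu(OAc)2·H2O (5 mol %), 1,2-bis(diphenylphosphino)benzene (5 mol %), (EtO)2MeSiH, t-BuOH, toluene, rt
Reagents that add atoms: none
Why: Copper hydride conjugate reduction; the phosphine-ligated copper hydride adds 1,4 to the enoate and does not insert into aryl–bromine or benzyl–oxygen bonds, which catalytic hydrogenation over palladium would cleave.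

**Step 5**
Reactants: 6 tert-butyl 3-[4-(benzyloxy)-2-bromo-3,5-dimethoxyphenyl]propanoate; 7 methyl acrylate
Product: 8 methyl (E)-3-{3-(benzyloxy)-6-[3-(tert-butoxy)-3-oxopropyl]-2,4-dimethoxyphenyl}prop-2-enoate
Conditions: Pd2(dba)3 (2.5 mol %), [HP(t-Bu)3]BF4 (10 mol %), Cy2NMe, dioxane, 90 °C
Reagents that add atoms: none
Why: Heck coupling; the bulky, electron-rich phosphine lets zerovalent palladium insert into the electron-rich, di-ortho-substituted aryl bromide, and syn insertion with β-hydride elimination gives the (E)-cinnamate that carries C1, C2 and C9'.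

**Step 6**
Reactants: 9 4-bromo-2,6-dimethoxyphenol
Product: 10 2-(benzyloxy)-5-bromo-1,3-dimethoxybenzene
Conditions: BnBr, K2CO3, DMF, 60 °C
Reagents that add atoms: benzyl bromide, BrCc1ccccc1
Why: Williamson etherification, as in step 1, so that both phenols of the target carry the same protecting group.

**Step 7**
Reactants: 10 2-(benzyloxy)-5-bromo-1,3-dimethoxybenzene
Product: 13 [4-(benzyloxy)-3,5-dimethoxyphenyl]boronic acid, via aryllithium 11 (not isolated), via lithium aryltriisopropoxyborate 12 (not isolated)
Conditions: n-BuLi, THF, −78 °C; B(OiPr)3, −78 °C → rt; 1 M HCl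
Reagents that add atoms: triisopropyl borate, CC(C)OB(OC(C)C)OC(C)C; water, O
Why: Bromine–lithium exchange is fast at −78 °C and the aryllithium is trapped by the borate ester; acid hydrolysis of the ate complex releases the boronic acid.

**Step 8**
Reactants: 8 methyl (E)-3-{3-(benzyloxy)-6-[3-(tert-butoxy)-3-oxopropyl]-2,4-dimethoxyphenyl}prop-2-enoate; 13 [4-(benzyloxy)-3,5-dimethoxyphenyl]boronic acid
Product: 14 methyl (3R)-3-[4-(benzyloxy)-3,5-dimethoxyphenyl]-3-{3-(benzyloxy)-6-[3-(tert-butoxy)-3-oxopropyl]-2,4-dimethoxyphenyl}propanoate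
Conditions: Rh(acac)(C2H4)2 (3 mol %), (S)-BINAP (4.5 mol %), 13 (4 equiv), dioxane/H2O (10:1), 100 °C
Reagents that add atoms: none
Why: Hayashi–Miyaura asymmetric 1,4-addition with monovalent rhodium; the aryl–rhodium species inserts the enoate and water releases the product from the oxa-π-allyl complex. With (S)-BINAP the aryl group is delivered to the α-si face of an (E)-enoate, which corresponds to (R) at C1 here because ring A outranks the incoming ring.

**Step 9**
Reactants: 14 methyl (3R)-3-[4-(benzyloxy)-3,5-dimethoxyphenyl]-3-{3-(benzyloxy)-6-[3-(tert-butoxy)-3-oxopropyl]-2,4-dimethoxyphenyl}propanoate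
Product: 16 3-tert-butyl 2-methyl (1R,2S,3S)-7-(benzyloxy)-1-[4-(benzyloxy)-3,5-dimethoxyphenyl]-6,8-dimethoxy-1,2,3,4-tetrahydronaphthalene-2,3-dicarboxylate, via dilithium bis-enolate 15 (not isolated)
Conditions: LiN(iPr)2 (2.3 equiv), THF, −78 °C (14 added slowly to the base); Fe(acac)3 (2.2 equiv), THF, 0.01 M, −78 → 0 °C; aq. NH4Cl
Reagents that add atoms: none
Why: Both ester α-carbons are deprotonated, and trivalent iron oxidises one lithium enolate to an α-ester radical, which adds to the second enolate held on the neighbouring ortho arm; a second one-electron oxidation of the resulting radical anion gives the neutral diester. The closest known reaction type is the intramolecular oxidative coupling of diester bis-enolates to cyclic trans-1,2-diesters, together with iron- and copper-mediated couplings of ester and imide enolates. Ring B closes in 6-exo-trig mode with both new sp3 carbons in the ring. C2 is controlled by C1 through allylic 1,3-strain: C1–H eclipses the enolate double bond, the tether from ring A occupies one face and the pendant aryl the other, so C3 arrives anti to the aryl and C9' ends trans to it. C3 is set in a chair-like transition structure that keeps the bulky tert-butyl ester pseudo-equatorial and therefore trans to C9'. The step needs cyclisation to beat chain-to-chain coupling, which the ortho disposition of the two arms and high dilution should secure. It also needs an oxidant too weak to attack the benzylated trialkoxyarenes, which holds for Fe(acac)3. The diarylmethine C1–H is kinetically far less acidic than the ester α-protons, so C1 is not touched.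

**Step 10**
Reactants: 16 3-tert-butyl 2-methyl (1R,2S,3S)-7-(benzyloxy)-1-[4-(benzyloxy)-3,5-dimethoxyphenyl]-6,8-dimethoxy-1,2,3,4-tetrahydronaphthalene-2,3-dicarboxylate
Product: 17 (1R,2S,3S)-7-(benzyloxy)-1-[4-(benzyloxy)-3,5-dimethoxyphenyl]-6,8-dimethoxy-2-(methoxycarbonyl)-1,2,3,4-tetrahydronaphthalene-3-carboxylic acid
Conditions: CF3CO2H, Et3SiH, CH2Cl2, 0 °C → rt
Reagents that add atoms: none
Why: Acidolysis of the tert-butyl ester by alkyl–oxygen cleavage leaves the methyl ester and the aryl benzyl ethers; the silane reduces the tert-butyl cation before it can alkylate the electron-rich rings.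

**Step 11**
Reactants: 17 (1R,2S,3S)-7-(benzyloxy)-1-[4-(benzyloxy)-3,5-dimethoxyphenyl]-6,8-dimethoxy-2-(methoxycarbonyl)-1,2,3,4-tetrahydronaphthalene-3-carboxylic acid
Product: 18 methyl (1R,2S,3S)-7-(benzyloxy)-1-[4-(benzyloxy)-3,5-dimethoxyphenyl]-3-(hydroxymethyl)-6,8-dimethoxy-1,2,3,4-tetrahydronaphthalene-2-carboxylate
Conditions: BH3·THF, THF, 0 °C → rt; then H2O
Reagents that add atoms: none
Why: Borane reduces a carboxylic acid through its acyloxyborane much faster than it reduces an ester, so only C9 reaches the alcohol level; the non-basic medium leaves C2 and C3 untouched.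

**Step 12**
Reactants: 18 methyl (1R,2S,3S)-7-(benzyloxy)-1-[4-(benzyloxy)-3,5-dimethoxyphenyl]-3-(hydroxymethyl)-6,8-dimethoxy-1,2,3,4-tetrahydronaphthalene-2-carboxylate
Product: 19 methyl (1R,2S,3S)-7-(benzyloxy)-1-[4-(benzyloxy)-3,5-dimethoxyphenyl]-3-{[(tert-butyldimethylsilyl)oxy]methyl}-6,8-dimethoxy-1,2,3,4-tetrahydronaphthalene-2-carboxylate
Conditions: TBSCl, imidazole, DMF, 0 °C → rt (run directly on crude 18)
Reagents that add atoms: tert-butyldimethylsilyl chloride, CC(C)(C)[Si](C)(C)Cl
Why: Silylation of the primary alcohol under weakly basic conditions blocks lactonisation onto the neighbouring methyl ester and does not epimerise C2.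

**Step 13**
Reactants: 19 methyl (1R,2S,3S)-7-(benzyloxy)-1-[4-(benzyloxy)-3,5-dimethoxyphenyl]-3-{[(tert-butyldimethylsilyl)oxy]methyl}-6,8-dimethoxy-1,2,3,4-tetrahydronaphthalene-2-carboxylate
Product: 20 [(1R,2S,3S)-7-(benzyloxy)-1-[4-(benzyloxy)-3,5-dimethoxyphenyl]-3-{[(tert-butyldimethylsilyl)oxy]methyl}-6,8-dimethoxy-1,2,3,4-tetrahydronaphthalen-2-yl]methanol
Conditions: LiAlH4, THF, 0 °C; then H2O, 15% aq. NaOH
Reagents that add atoms: none
Why: Hydride reduction of the methyl ester to the primary alcohol C9'–OH; silyl and benzyl ethers are stable, and hydride addition is much faster than enolisation, so C2 keeps its configuration and is no longer epimerisable afterwards.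

**Step 14**
Reactants: 20 [(1R,2S,3S)-7-(benzyloxy)-1-[4-(benzyloxy)-3,5-dimethoxyphenyl]-3-{[(tert-butyldimethylsilyl)oxy]methyl}-6,8-dimethoxy-1,2,3,4-tetrahydronaphthalen-2-yl]methanol
Product: 21 sodium [(1R,2S,3S)-7-(benzyloxy)-1-[4-(benzyloxy)-3,5-dimethoxyphenyl]-3-{[(tert-butyldimethylsilyl)oxy]methyl}-6,8-dimethoxy-1,2,3,4-tetrahydronaphthalen-2-yl]methyl sulfate
Conditions: SO3·pyridine (3 equiv), pyridine, rt; aq. NaHCO3
Reagents that add atoms: sulfur trioxide–pyridine complex, O=S(=O)=O.c1ccncc1; sodium hydrogencarbonate, [Na+].OC([O-])=O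
Why: O-Sulfation of the only free hydroxyl by the SO3–amine complex; the silyl ether and benzyl ethers are inert in pyridine, and bicarbonate converts the pyridinium salt into the stable sodium salt.

**Step 15**
Reactants: 21 sodium [(1R,2S,3S)-7-(benzyloxy)-1-[4-(benzyloxy)-3,5-dimethoxyphenyl]-3-{[(tert-butyldimethylsilyl)oxy]methyl}-6,8-dimethoxy-1,2,3,4-tetrahydronaphthalen-2-yl]methyl sulfate
Product: 22 sodium [(1R,2S,3S)-7-(benzyloxy)-1-[4-(benzyloxy)-3,5-dimethoxyphenyl]-3-(hydroxymethyl)-6,8-dimethoxy-1,2,3,4-tetrahydronaphthalen-2-yl]methyl sulfate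
Conditions: HF·pyridine, pyridine/THF, 0 °C → rt; aq. NaHCO3
Reagents that add atoms: none
Why: Fluoride-driven cleavage of the primary silyl ether; the pyridine buffer keeps the medium too weakly acidic to solvolyse the sulfate monoester, which stays as its sodium salt.

**Step 16**
Reactants: 22 sodium [(1R,2S,3S)-7-(benzyloxy)-1-[4-(benzyloxy)-3,5-dimethoxyphenyl]-3-(hydroxymethyl)-6,8-dimethoxy-1,2,3,4-tetrahydronaphthalen-2-yl]methyl sulfate
Product: 23 [(1R,2S,3S)-7-hydroxy-1-(4-hydroxy-3,5-dimethoxyphenyl)-3-(hydroxymethyl)-6,8-dimethoxy-1,2,3,4-tetrahydronaphthalen-2-yl]methyl hydrogen sulfate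
Conditions: H2 (1 atm), Pd/C, MeOH, rt; then aq. HCl (1.0 equiv), 0 °C, C18 desalting, lyophilisation
Reagents that add atoms: none
Why: Hydrogenolysis of the two aryl benzyl ethers; alkyl sulfate salts and the hindered diarylmethine C1–aryl bonds are not cleaved under these conditions, and one equivalent of acid in the cold gives the hydrogen sulfate.

## Compound list

1 | syringaldehyde (4-hydroxy-3,5-dimethoxybenzaldehyde) | COc1cc(C=O)cc(OC)c1O | starting material
2 | 4-(benzyloxy)-3,5-dimethoxybenzaldehyde | COc1cc(C=O)cc(OC)c1OCc1ccccc1 | intermediate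
3 | 4-(benzyloxy)-2-bromo-3,5-dimethoxybenzaldehyde | COc1cc(C=O)c(Br)c(OC)c1OCc1ccccc1 | intermediate
4 | tert-butyl diethylphosphonoacetate | CCOP(=O)(OCC)CC(=O)OC(C)(C)C | starting material
5 | tert-butyl (E)-3-[4-(benzyloxy)-2-bromo-3,5-dimethoxyphenyl]prop-2-enoate | COc1cc(/C=C/C(=O)OC(C)(C)C)c(Br)c(OC)c1OCc1ccccc1 | intermediate
6 | tert-butyl 3-[4-(benzyloxy)-2-bromo-3,5-dimethoxyphenyl]propanoate | COc1cc(CCC(=O)OC(C)(C)C)c(Br)c(OC)c1OCc1ccccc1 | intermediate
7 | methyl acrylate | C=CC(=O)OC | starting material
8 | methyl (E)-3-{3-(benzyloxy)-6-[3-(tert-butoxy)-3-oxopropyl]-2,4-dimethoxyphenyl}prop-2-enoate | COC(=O)/C=C/c1c(CCC(=O)OC(C)(C)C)cc(OC)c(OCc2ccccc2)c1OC | intermediate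
9 | 4-bromo-2,6-dimethoxyphenol | COc1cc(Br)cc(OC)c1O | starting material
10 | 2-(benzyloxy)-5-bromo-1,3-dimethoxybenzene | COc1cc(Br)cc(OC)c1OCc1ccccc1 | intermediate
11 | [4-(benzyloxy)-3,5-dimethoxyphenyl]lithium (not isolated) | [Li]c1cc(OC)c(OCc2ccccc2)c(OC)c1 | intermediate
12 | lithium [4-(benzyloxy)-3,5-dimethoxyphenyl]tri(propan-2-yloxy)borate (not isolated) | [Li+].CC(C)O[B-](OC(C)C)(OC(C)C)c1cc(OC)c(OCc2ccccc2)c(OC)c1 | intermediate
13 | [4-(benzyloxy)-3,5-dimethoxyphenyl]boronic acid | OB(O)c1cc(OC)c(OCc2ccccc2)c(OC)c1 | intermediate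
14 | methyl (3R)-3-[4-(benzyloxy)-3,5-dimethoxyphenyl]-3-{3-(benzyloxy)-6-[3-(tert-butoxy)-3-oxopropyl]-2,4-dimethoxyphenyl}propanoate | COc1cc([C@@H](CC(=O)OC)c2c(CCC(=O)OC(C)(C)C)cc(OC)c(OCc3ccccc3)c2OC)cc(OC)c1OCc1ccccc1 | intermediate
15 | dilithium bis-enolate of 14 (C1 R, enolate geometries not defined; not isolated) | COc1cc([C@@H](C=C(O[Li])OC)c2c(CC=C(O[Li])OC(C)(C)C)cc(OC)c(OCc3ccccc3)c2OC)cc(OC)c1OCc1ccccc1 | intermediate
16 | 3-tert-butyl 2-methyl (1R,2S,3S)-7-(benzyloxy)-1-[4-(benzyloxy)-3,5-dimethoxyphenyl]-6,8-dimethoxy-1,2,3,4-tetrahydronaphthalene-2,3-dicarboxylate | COc1cc([C@@H]2c3c(cc(OC)c(OCc4ccccc4)c3OC)C[C@H](C(=O)OC(C)(C)C)[C@H]2C(=O)OC)cc(OC)c1OCc1ccccc1 | intermediate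
17 | (1R,2S,3S)-7-(benzyloxy)-1-[4-(benzyloxy)-3,5-dimethoxyphenyl]-6,8-dimethoxy-2-(methoxycarbonyl)-1,2,3,4-tetrahydronaphthalene-3-carboxylic acid | COc1cc([C@@H]2c3c(cc(OC)c(OCc4ccccc4)c3OC)C[C@H](C(=O)O)[C@H]2C(=O)OC)cc(OC)c1OCc1ccccc1 | intermediate
18 | methyl (1R,2S,3S)-7-(benzyloxy)-1-[4-(benzyloxy)-3,5-dimethoxyphenyl]-3-(hydroxymethyl)-6,8-dimethoxy-1,2,3,4-tetrahydronaphthalene-2-carboxylate | COc1cc([C@@H]2c3c(cc(OC)c(OCc4ccccc4)c3OC)C[C@H](CO)[C@H]2C(=O)OC)cc(OC)c1OCc1ccccc1 | intermediate
19 | methyl (1R,2S,3S)-7-(benzyloxy)-1-[4-(benzyloxy)-3,5-dimethoxyphenyl]-3-{[(tert-butyldimethylsilyl)oxy]methyl}-6,8-dimethoxy-1,2,3,4-tetrahydronaphthalene-2-carboxylate | COc1cc([C@@H]2c3c(cc(OC)c(OCc4ccccc4)c3OC)C[C@H](CO[Si](C)(C)C(C)(C)C)[C@H]2C(=O)OC)cc(OC)c1OCc1ccccc1 | intermediate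
20 | [(1R,2S,3S)-7-(benzyloxy)-1-[4-(benzyloxy)-3,5-dimethoxyphenyl]-3-{[(tert-butyldimethylsilyl)oxy]methyl}-6,8-dimethoxy-1,2,3,4-tetrahydronaphthalen-2-yl]methanol | COc1cc([C@@H]2c3c(cc(OC)c(OCc4ccccc4)c3OC)C[C@H](CO[Si](C)(C)C(C)(C)C)[C@H]2CO)cc(OC)c1OCc1ccccc1 | intermediate
21 | sodium [(1R,2S,3S)-7-(benzyloxy)-1-[4-(benzyloxy)-3,5-dimethoxyphenyl]-3-{[(tert-butyldimethylsilyl)oxy]methyl}-6,8-dimethoxy-1,2,3,4-tetrahydronaphthalen-2-yl]methyl sulfate | COc1cc([C@@H]2c3c(cc(OC)c(OCc4ccccc4)c3OC)C[C@H](CO[Si](C)(C)C(C)(C)C)[C@H]2COS(=O)(=O)[O-])cc(OC)c1OCc1ccccc1.[Na+] | intermediate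
22 | sodium [(1R,2S,3S)-7-(benzyloxy)-1-[4-(benzyloxy)-3,5-dimethoxyphenyl]-3-(hydroxymethyl)-6,8-dimethoxy-1,2,3,4-tetrahydronaphthalen-2-yl]methyl sulfate | COc1cc([C@@H]2c3c(cc(OC)c(OCc4ccccc4)c3OC)C[C@H](CO)[C@H]2COS(=O)(=O)[O-])cc(OC)c1OCc1ccccc1.[Na+] | intermediate
23 | [(1R,2S,3S)-7-hydroxy-1-(4-hydroxy-3,5-dimethoxyphenyl)-3-(hydroxymethyl)-6,8-dimethoxy-1,2,3,4-tetrahydronaphthalen-2-yl]methyl hydrogen sulfate | COc1cc([C@@H]2c3c(cc(OC)c(O)c3OC)C[C@H](CO)[C@H]2COS(=O)(=O)O)cc(OC)c1O | target

## Step count and least certain steps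

Total: 16 steps. Longest linear sequence: 14 steps (steps 1–5 and 8–16); steps 6 and 7 form the convergent branch.

**Step 9 (key step).**
- Most likely to go wrong: coupling between chains, or simple re-protonation, can compete with ring closure, because the radical has to reach the second enolate across a di-ortho-substituted arene. Control at C3 (and less probably at C2) may also be incomplete. Base equilibration is not a safe remedy: with the peri C8 methoxy group the all-trans isomer need not be the most stable, so the quench is kept cold and neutral and minor isomers would be removed at 16.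
- Fallback, from 14 back to 17: the tert-butyl ester of 14 is cleaved first (CF3CO2H, Et3SiH) to 3-[4-(benzyloxy)-2-{(1R)-1-[4-(benzyloxy)-3,5-dimethoxyphenyl]-3-methoxy-3-oxopropyl}-3,5-dimethoxyphenyl]propanoic acid F1. Three equivalents of LiN(iPr)2 in THF convert it into the trilithium carboxylate-enediolate/ester-enolate F2. One equivalent of I2 then iodinates one α-carbon, and the other displaces iodide within the tether. This two-electron sequence is the iodine coupling of carboxylic acid dianions and ester enolates to succinates. It avoids free radicals and delivers the acid 17 directly.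

**Step 8.**
- Most likely to go wrong: slow insertion at a β-carbon flanked by two ortho substituents, protodeboronation of the electron-rich boronic acid at 100 °C, and eroded facial selectivity on such a twisted cinnamate.
- Fallback, from 6 back to 14: auxiliary control replaces catalyst control. Heck coupling of 6 with (4S)-3-acryloyl-4-phenyl-1,3-oxazolidin-2-one F3 gives (4S)-3-[(E)-3-{3-(benzyloxy)-6-[3-(tert-butoxy)-3-oxopropyl]-2,4-dimethoxyphenyl}prop-2-enoyl]-4-phenyl-1,3-oxazolidin-2-one F4. The aryllithium 11 is transmetallated with MgBr2·OEt2 to [4-(benzyloxy)-3,5-dimethoxyphenyl]magnesium bromide F5. With CuBr·SMe2 this adds to the chelated s-cis imide on the face away from the phenyl group, giving (4S)-3-[(3R)-3-[4-(benzyloxy)-3,5-dimethoxyphenyl]-3-{3-(benzyloxy)-6-[3-(tert-butoxy)-3-oxopropyl]-2,4-dimethoxyphenyl}propanoyl]-4-phenyl-1,3-oxazolidin-2-one F6. Methanolysis with MeOMgBr in MeOH/THF returns 14 and the auxiliary.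

**Step 5.**
- Most likely to go wrong: sluggish oxidative addition into the electron-rich, di-ortho-substituted bromide, with reductive loss of bromine as the competing path.
- Fallback, from 6 back to 8: Suzuki–Miyaura coupling of 6 with commercial methyl (E)-3-(4,4,5,5-tetramethyl-1,3,2-dioxaborolan-2-yl)prop-2-enoate (Pd(OAc)2, 2-dicyclohexylphosphino-2',6'-dimethoxybiphenyl, K3PO4, toluene/H2O). This replaces alkene insertion and β-hydride elimination by transmetallation and gives 8 directly.

**Step 4.**
- Most likely to go wrong: incomplete reduction of the ortho-substituted cinnamate, or partial loss of the aryl bromide if a less selective reductant has to be used.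
- Fallback, from 3 back to 6: the arm is built by alkylation instead of olefination and reduction. NaBH4 reduces 3 to [4-(benzyloxy)-2-bromo-3,5-dimethoxyphenyl]methanol F7. PBr3 gives 2-(benzyloxy)-4-bromo-5-(bromomethyl)-1,3-dimethoxybenzene F8. The lithium enolate of tert-butyl acetate F9 (tert-butyl acetate, LiN(iPr)2, THF, −78 °C) displaces the benzylic bromide to give 6.

**Step 15.**
- Most likely to go wrong: partial solvolysis of the sulfate during desilylation, or losses on purifying a polar sulfate salt twice.
- Fallback, from 18 back to 23: the silyl ether is replaced by a third benzyl ether so that no deprotection follows sulfation except the final hydrogenolysis. Compound 18 is benzylated under neutral conditions (2-(benzyloxy)-1-methylpyridinium triflate, MgO, PhCF3, 85 °C) to methyl (1R,2S,3S)-7-(benzyloxy)-1-[4-(benzyloxy)-3,5-dimethoxyphenyl]-3-[(benzyloxy)methyl]-6,8-dimethoxy-1,2,3,4-tetrahydronaphthalene-2-carboxylate F10. LiAlH4 gives [(1R,2S,3S)-7-(benzyloxy)-1-[4-(benzyloxy)-3,5-dimethoxyphenyl]-3-[(benzyloxy)methyl]-6,8-dimethoxy-1,2,3,4-tetrahydronaphthalen-2-yl]methanol F11. SO3·pyridine and NaHCO3 give its sodium sulfate F12. Hydrogenolysis of all three benzyl ethers and acidification as in step 16 give 23. This is two steps shorter; it is kept in reserve because benzyl transfer could also alkylate the electron-rich rings.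

## Further compounds

F1 | step 9 | 3-[4-(benzyloxy)-2-{(1R)-1-[4-(benzyloxy)-3,5-dimethoxyphenyl]-3-methoxy-3-oxopropyl}-3,5-dimethoxyphenyl]propanoic acid | COc1cc([C@@H](CC(=O)OC)c2c(CCC(=O)O)cc(OC)c(OCc3ccccc3)c2OC)cc(OC)c1OCc1ccccc1
F2 | step 9 | trilithium carboxylate-enediolate/ester-enolate of F1 | COc1cc([C@@H](C=C(O[Li])OC)c2c(CC=C(O[Li])O[Li])cc(OC)c(OCc3ccccc3)c2OC)cc(OC)c1OCc1ccccc1
F3 | step 8 | (4S)-3-acryloyl-4-phenyl-1,3-oxazolidin-2-one | C=CC(=O)N1[C@@H](c2ccccc2)COC1=O
F4 | step 8 | (4S)-3-[(E)-3-{3-(benzyloxy)-6-[3-(tert-butoxy)-3-oxopropyl]-2,4-dimethoxyphenyl}prop-2-enoyl]-4-phenyl-1,3-oxazolidin-2-one | COc1cc(CCC(=O)OC(C)(C)C)c(/C=C/C(=O)N2[C@@H](c3ccccc3)COC2=O)c(OC)c1OCc1ccccc1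
F5 | step 8 | [4-(benzyloxy)-3,5-dimethoxyphenyl]magnesium bromide | Br[Mg]c1cc(OC)c(OCc2ccccc2)c(OC)c1
F6 | step 8 | (4S)-3-[(3R)-3-[4-(benzyloxy)-3,5-dimethoxyphenyl]-3-{3-(benzyloxy)-6-[3-(tert-butoxy)-3-oxopropyl]-2,4-dimethoxyphenyl}propanoyl]-4-phenyl-1,3-oxazolidin-2-one | COc1cc([C@@H](CC(=O)N2[C@@H](c3ccccc3)COC2=O)c2c(CCC(=O)OC(C)(C)C)cc(OC)c(OCc3ccccc3)c2OC)cc(OC)c1OCc1ccccc1
F0 | step 5 | none | none
F7 | step 4 | [4-(benzyloxy)-2-bromo-3,5-dimethoxyphenyl]methanol | COc1cc(CO)c(Br)c(OC)c1OCc1ccccc1
F8 | step 4 | 2-(benzyloxy)-4-bromo-5-(bromomethyl)-1,3-dimethoxybenzene | COc1cc(CBr)c(Br)c(OC)c1OCc1ccccc1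
F9 | step 4 | lithium enolate of tert-butyl acetate | C=C(O[Li])OC(C)(C)C
F10 | step 15 | methyl (1R,2S,3S)-7-(benzyloxy)-1-[4-(benzyloxy)-3,5-dimethoxyphenyl]-3-[(benzyloxy)methyl]-6,8-dimethoxy-1,2,3,4-tetrahydronaphthalene-2-carboxylate | COc1cc([C@@H]2c3c(cc(OC)c(OCc4ccccc4)c3OC)C[C@H](COCc3ccccc3)[C@H]2C(=O)OC)cc(OC)c1OCc1ccccc1
F11 | step 15 | [(1R,2S,3S)-7-(benzyloxy)-1-[4-(benzyloxy)-3,5-dimethoxyphenyl]-3-[(benzyloxy)methyl]-6,8-dimethoxy-1,2,3,4-tetrahydronaphthalen-2-yl]methanol | COc1cc([C@@H]2c3c(cc(OC)c(OCc4ccccc4)c3OC)C[C@H](COCc3ccccc3)[C@H]2CO)cc(OC)c1OCc1ccccc1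
F12 | step 15 | sodium [(1R,2S,3S)-7-(benzyloxy)-1-[4-(benzyloxy)-3,5-dimethoxyphenyl]-3-[(benzyloxy)methyl]-6,8-dimethoxy-1,2,3,4-tetrahydronaphthalen-2-yl]methyl sulfate | COc1cc([C@@H]2c3c(cc(OC)c(OCc4ccccc4)c3OC)C[C@H](COCc3ccccc3)[C@H]2COS(=O)(=O)[O-])cc(OC)c1OCc1ccccc1.[Na+]
A1 | alternative 1 | (4S)-4-benzyl-3-[(E)-3-(4-hydroxy-3,5-dimethoxyphenyl)prop-2-enoyl]-1,3-oxazolidin-2-one | COc1cc(/C=C/C(=O)N2[C@@H](Cc3ccccc3)COC2=O)cc(OC)c1O
A2 | alternative 1 | (4S,4'S)-3,3'-{[(1R,2S)-7-hydroxy-1-(4-hydroxy-3,5-dimethoxyphenyl)-6,8-dimethoxy-1,2-dihydronaphthalene-2,3-diyl]dicarbonyl}bis(4-benzyl-1,3-oxazolidin-2-one) | COc1cc([C@@H]2c3c(cc(OC)c(O)c3OC)C=C(C(=O)N3[C@@H](Cc4ccccc4)COC3=O)[C@H]2C(=O)N2[C@@H](Cc3ccccc3)COC2=O)cc(OC)c1O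
A3 | alternative 2 | (3S)-7-(benzyloxy)-3-[(benzyloxy)methyl]-6,8-dimethoxy-3,4-dihydronaphthalene (C1=C2 alkene, target locants) | COc1cc2c(c(OC)c1OCc1ccccc1)C=C[C@@H](COCc1ccccc1)C2
A4 | alternative 2 | 2-(iodomethyl)-4,4,5,5-tetramethyl-1,3,2-dioxaborolane | ICB1OC(C)(C)C(C)(C)O1
A5 | alternative 2 | 2-{[(1R,2S,3S)-7-(benzyloxy)-1-[4-(benzyloxy)-3,5-dimethoxyphenyl]-3-[(benzyloxy)methyl]-6,8-dimethoxy-1,2,3,4-tetrahydronaphthalen-2-yl]methyl}-4,4,5,5-tetramethyl-1,3,2-dioxaborolane | COc1cc([C@@H]2c3c(cc(OC)c(OCc4ccccc4)c3OC)C[C@H](COCc3ccccc3)[C@H]2CB2OC(C)(C)C(C)(C)O2)cc(OC)c1OCc1ccccc1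
A6 | alternative 3 | (3R,4R)-3-{[(tert-butyldimethylsilyl)oxy]methyl}-4-(3-hydroxy-2,4-dimethoxyphenyl)-4-(4-hydroxy-3,5-dimethoxyphenyl)butanal | COc1cc([C@H](c2ccc(OC)c(O)c2OC)[C@@H](CC=O)CO[Si](C)(C)C(C)(C)C)cc(OC)c1O
A7 | alternative 3 | formaldehyde | C=O
A8 | alternative 3 | (1R,2S,3S)-2-{[(tert-butyldimethylsilyl)oxy]methyl}-7-hydroxy-1-(4-hydroxy-3,5-dimethoxyphenyl)-6,8-dimethoxy-1,2,3,4-tetrahydronaphthalene-3-carbaldehyde | COc1cc([C@@H]2c3c(cc(OC)c(O)c3OC)C[C@H](C=O)[C@H]2CO[Si](C)(C)C(C)(C)C)cc(OC)c1O
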